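Drimane numbering is used. Read literally, the target is a cis-decalin: H5, CH3-10 and C11 lie on one face and the 3-acetoxy group on the other. An (E,E)-polyene bicyclization would give the trans-decalin, so ring B has to be in place before ring A closes.
Cuts: O-acetyl, C11–OAr (isofraxidin, both coumarin rings bought), C8=C12, C9–C11, then C4–C5 (ring A), then C10–C1.
Forward: ring B is bought as 3-methylcyclohexenone, the chain C1–C4 is joined at C10, and ring A is closed last when C5 opens a C3–C4 epoxide.
Enabling feature: C5 of ring B stands next to the quaternary C10, which carries the four-atom chain C1–C4 ending in a tertiary epoxide carbon. Such a tether reaches the flat C5 only on its own face, and this enforces the cis ring fusion.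
Helper: a carbonyl group at C6 makes C5 an enol-ether carbon. It is then shifted to C8 (1,3-transposition), where it serves the C9–C11 aldol and the C12 methylenation and so disappears.
Stereochemistry: C10 by Cu-catalysed conjugate addition, C3 by Shi epoxidation, C5 by the tether, C9 by aldol attack on the convex face.

Key step: step 5

Assumption: the descriptors of the SMILES are taken literally (3S,5R,9R,10R, cis-fused), and the L-fructose-derived antipode of the Shi ketone is taken as an accessible catalyst.

Step 1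
Reactants: 1 3-methylcyclohex-2-en-1-one; 2 5-bromo-2-methylpent-2-ene
Product: 5 (3R)-3-methyl-3-(4-methylpent-3-en-1-yl)cyclohexan-1-one, via homoprenylmagnesium bromide 3 (not isolated), via bromomagnesium enolate 4 (not isolated)
Conditions: Mg, Et2O; Cu(OTf)2 (3 mol %), chiral hydroxy-functionalised imidazolinium salt (NHC precursor, 4 mol %), Et2O, −30 °C, then 1; 1 M HCl
Reagents that add atoms: none
Why: Copper-catalysed asymmetric conjugate addition of a Grignard reagent to a β-substituted cyclic enone should create the quaternary C10, and the ligand antipode is chosen so that the (R)-ketone forms.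

Step 2
Reactants: 5 (3R)-3-methyl-3-(4-methylpent-3-en-1-yl)cyclohexan-1-one
Product: 6 (5S)-5-methyl-5-(4-methylpent-3-en-1-yl)cyclohex-2-en-1-one
Conditions: IBX (1.5 equiv), DMSO, 70 °C
Reagents that add atoms: none
Why: IBX dehydrogenation of a ketone can run only toward C7–C8, because C10 on the other side bears no hydrogen, and no stereocentre is touched.

Step 3
Reactants: 6 (5S)-5-methyl-5-(4-methylpent-3-en-1-yl)cyclohex-2-en-1-one
Product: 7 (5S)-5-{2-[(2S)-3,3-dimethyloxiran-2-yl]ethyl}-5-methylcyclohex-2-en-1-one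
Conditions: L-fructose-derived Shi ketone (30 mol %), KHSO5 (Oxone), K2CO3, Bu4NHSO4, MeCN–dimethoxymethane/aq Na2B4O7 buffer, 0 °C
Reagents that add atoms: potassium peroxymonosulfate [K+].[O-]S(=O)(=O)OO
Why: In the Shi epoxidation the chiral dioxirane should attack only the electron-rich trisubstituted alkene and not the enone, and this catalyst antipode should give the (S)-epoxide, which is the later C3.

Step 4
Reactants: 7 (5S)-5-{2-[(2S)-3,3-dimethyloxiran-2-yl]ethyl}-5-methylcyclohex-2-en-1-one
Product: 8 tert-butyl{[(3S)-3-{2-[(2S)-3,3-dimethyloxiran-2-yl]ethyl}-3-methylcyclohexa-1,5-dien-1-yl]oxy}dimethylsilane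
Conditions: LiN(i-Pr)2 (1.1 equiv), THF, −78 °C; t-BuMe2SiCl, DMPU, −78 to 0 °C
Reagents that add atoms: tert-butyldimethylsilyl chloride CC(C)(C)[Si](C)(C)Cl
Why: Kinetic deprotonation of a cyclohexenone takes the α′-hydrogen, here at C5 (the only sp3 α-carbon), and O-silylation gives the cross-conjugated 2-silyloxydiene while the epoxide stays inert to the amide base in the cold.

Step 5
Reactants: 8 tert-butyl{[(3S)-3-{2-[(2S)-3,3-dimethyloxiran-2-yl]ethyl}-3-methylcyclohexa-1,5-dien-1-yl]oxy}dimethylsilane
Product: 9 (4aS,7S,8aR)-7-hydroxy-4a,8,8-trimethyl-4a,5,6,7,8,8a-hexahydronaphthalen-1(4H)-one (cis-fused, carbonyl at C6)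
Conditions: MeAlCl2 (1.5 equiv), CH2Cl2, −78 °C; aq NaHCO3
Reagents that add atoms: none
Why: MeAlCl2 binds the epoxide oxygen and loosens the tertiary C4–O bond, the enol-ether carbon C5 attacks C4 from the rear, and loss of the silyl group from the resulting oxocarbenium ion restores the C6 enone. The closest known reaction type is the epoxide-initiated cation–olefin cyclization terminated by a silyl enol ether, which itself copies the first C4–C5 bond formation of the terpene cyclases. Ring A closes by a 6-endo opening of the epoxide at its tertiary carbon (enol-endo for the nucleophile) through a chair in which the C3–O–Al bond lies equatorial. C5 is the only new stereocentre and is controlled by the tether: the chain C1–C4 hangs from the quaternary C10 next to the flat C5, so C4 can reach the p-orbital of C5 only on the face that C1 occupies, which leaves H5 on the face of CH3-10 (cis-fusion), whereas C3 keeps its configuration because its C–O bond stays intact, and the (S)-epoxide is the one that fits this chair. The step needs attack at C4 and not at C3, which is secured by the cationic character of the tertiary carbon under a Lewis acid and by the six-membered chair, and it needs C- rather than O-attack, which only the six-membered geometry allows. It also needs ring closure to outrun the hydride shift of the opened epoxide, which is favoured by the high nucleophilicity of the 2-silyloxydiene and by the gem-disubstitution at C10 and C4.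

Step 6
Reactants: 9 (4aS,7S,8aR)-7-hydroxy-4a,8,8-trimethyl-4a,5,6,7,8,8a-hexahydronaphthalen-1(4H)-one
Product: 10 (4aS,7S,8aR)-4a,8,8-trimethyl-1,4,4a,5,6,7,8,8a-octahydronaphthalene-1,7-diol (configuration at the new C6 carbinol of no consequence)
Conditions: NaBH4, CeCl3·7H2O, MeOH, −40 °C
Reagents that add atoms: none
Why: The Luche reduction is 1,2-selective and non-basic, so the epimerisable C5 next to the carbonyl should survive, and the new carbinol centre is only transient.

Step 7
Reactants: 10 (4aS,7S,8aR)-4a,8,8-trimethyl-1,4,4a,5,6,7,8,8a-octahydronaphthalene-1,7-diol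
Product: 11 (4aR,6S,8aS)-5,5,8a-trimethyl-1,2,4a,5,6,7,8,8a-octahydronaphthalene-2,6-diol (hydroxyl now at C8, alkene C6=C7)
Conditions: Ph3SiOReO3 (5 mol %), Et2O, 0 °C
Reagents that add atoms: none
Why: The rhenium-oxo-catalysed 1,3-transposition of allylic alcohols ([3,3] shift of the perrhenate ester) should move the oxygen from the crowded C6, which is pressed against the C4 methyl groups, to the freer C8 without touching C5.

Step 8
Reactants: 11 (4aR,6S,8aS)-5,5,8a-trimethyl-1,2,4a,5,6,7,8,8a-octahydronaphthalene-2,6-diol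
Product: 12 (4aR,6S,8aS)-6-hydroxy-5,5,8a-trimethyl-4a,5,6,7,8,8a-hexahydronaphthalen-2(1H)-one
Conditions: MnO2 (excess), CH2Cl2, rt
Reagents that add atoms: none
Why: MnO2 oxidises only the allylic alcohol at C8 and leaves the saturated, hindered C3 hydroxyl untouched.

Step 9
Reactants: 12 (4aR,6S,8aS)-6-hydroxy-5,5,8a-trimethyl-4a,5,6,7,8,8a-hexahydronaphthalen-2(1H)-one
Product: 13 (1R,4aR,6S,8aR)-6-hydroxy-1-(hydroxymethyl)-5,5,8a-trimethyl-4a,5,6,7,8,8a-hexahydronaphthalen-2(1H)-one
Conditions: LiN(i-Pr)2 (2.3 equiv), THF, −78 °C; monomeric HCHO in THF, −78 °C; AcOH, −78 °C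
Reagents that add atoms: formaldehyde C=O
Why: The kinetic α′-enolate of the enone can form only at C9, and in the aldol addition formaldehyde should enter from the convex face of the cis-decalin (the face of H5 and CH3-10, since ring A covers the other one), which sets C9 with C11 cis to CH3-10.

Step 10
Reactants: 13 (1R,4aR,6S,8aR)-6-hydroxy-1-(hydroxymethyl)-5,5,8a-trimethyl-4a,5,6,7,8,8a-hexahydronaphthalen-2(1H)-one
Product: 14 (1R,4aR,6S,8aR)-6-hydroxy-1-(hydroxymethyl)-5,5,8a-trimethyloctahydronaphthalen-2(1H)-one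
Conditions: H2 (1 atm), Pd/C, EtOAc, rt
Reagents that add atoms: none
Why: Heterogeneous hydrogenation saturates the disubstituted C6=C7 bond, creates no stereocentre, and its neutral medium should leave the β-hydroxy ketone and C9 unchanged.

Step 11
Reactants: 14 (1R,4aR,6S,8aR)-6-hydroxy-1-(hydroxymethyl)-5,5,8a-trimethyloctahydronaphthalen-2(1H)-one
Product: 15 (2S,4aR,5R,8aR)-5-(hydroxymethyl)-1,1,4a-trimethyl-6-methylidenedecahydronaphthalen-2-ol
Conditions: Zn, CH2Br2, TiCl4 (excess reagent), THF–CH2Cl2, 0 °C to rt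
Reagents that add atoms: dibromomethane BrCBr
Why: The Takai–Lombardo methylenation is non-basic, so it should convert the enolisable β-hydroxy ketone into the exocyclic alkene without retro-aldol cleavage or epimerisation at C9.

Step 12
Reactants: 15 (2S,4aR,5R,8aR)-5-(hydroxymethyl)-1,1,4a-trimethyl-6-methylidenedecahydronaphthalen-2-ol; 16 isofraxidin (7-hydroxy-6,8-dimethoxy-2H-chromen-2-one)
Product: 17 7-{[(1R,4aR,6S,8aR)-6-hydroxy-5,5,8a-trimethyl-2-methylidenedecahydronaphthalen-1-yl]methoxy}-6,8-dimethoxy-2H-chromen-2-one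
Conditions: PPh3, DIAD, toluene–THF, 0 to 40 °C
Reagents that add atoms: none
Why: In the Mitsunobu etherification the acidic coumarin phenol should displace the oxyphosphonium group of the primary C11 alcohol only, because the C3 hydroxyl next to the quaternary C4 is too hindered to be activated.

Step 13
Reactants: 17 7-{[(1R,4aR,6S,8aR)-6-hydroxy-5,5,8a-trimethyl-2-methylidenedecahydronaphthalen-1-yl]methoxy}-6,8-dimethoxy-2H-chromen-2-one
Product: 18 (2S,4aR,5R,8aR)-5-{[(6,8-dimethoxy-2-oxo-2H-chromen-7-yl)oxy]methyl}-1,1,4a-trimethyl-6-methylidenedecahydronaphthalen-2-yl acetate (target)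
Conditions: Ac2O, DMAP, pyridine, 40 °C
Reagents that add atoms: acetic anhydride CC(=O)OC(C)=O
Why: DMAP-catalysed acylation of the one remaining hydroxyl group proceeds with retention at C3 and leaves the lactone, aryl ether and alkene alone.

Compound list
1 | 3-methylcyclohex-2-en-1-one | CC1=CC(=O)CCC1 | starting material
2 | 5-bromo-2-methylpent-2-ene | CC(C)=CCCBr | starting material
3 | (4-methylpent-3-en-1-yl)magnesium bromide | CC(C)=CCC[Mg]Br | intermediate
4 | bromomagnesium enolate of 5 | CC(C)=CCC[C@@]1(C)CCCC(O[Mg]Br)=C1 | intermediate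
5 | (3R)-3-methyl-3-(4-methylpent-3-en-1-yl)cyclohexan-1-one | CC(C)=CCC[C@@]1(C)CCCC(=O)C1 | intermediate
6 | (5S)-5-methyl-5-(4-methylpent-3-en-1-yl)cyclohex-2-en-1-one | CC(C)=CCC[C@@]1(C)CC=CC(=O)C1 | intermediate
7 | (5S)-5-{2-[(2S)-3,3-dimethyloxiran-2-yl]ethyl}-5-methylcyclohex-2-en-1-one | CC1(C)O[C@H]1CC[C@@]2(C)CC=CC(=O)C2 | intermediate
8 | tert-butyl{[(3S)-3-{2-[(2S)-3,3-dimethyloxiran-2-yl]ethyl}-3-methylcyclohexa-1,5-dien-1-yl]oxy}dimethylsilane | CC1(C)O[C@H]1CC[C@@]2(C)CC=CC(O[Si](C)(C)C(C)(C)C)=C2 | intermediate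
9 | (4aS,7S,8aR)-7-hydroxy-4a,8,8-trimethyl-4a,5,6,7,8,8a-hexahydronaphthalen-1(4H)-one | C1=CC(=O)[C@H]2C(C)(C)[C@@H](O)CC[C@@]2(C)C1 | intermediate
10 | (4aS,7S,8aR)-4a,8,8-trimethyl-1,4,4a,5,6,7,8,8a-octahydronaphthalene-1,7-diol | C1=CC(O)[C@H]2C(C)(C)[C@@H](O)CC[C@@]2(C)C1 | intermediate
11 | (4aR,6S,8aS)-5,5,8a-trimethyl-1,2,4a,5,6,7,8,8a-octahydronaphthalene-2,6-diol | OC1C=C[C@H]2C(C)(C)[C@@H](O)CC[C@@]2(C)C1 | intermediate
12 | (4aR,6S,8aS)-6-hydroxy-5,5,8a-trimethyl-4a,5,6,7,8,8a-hexahydronaphthalen-2(1H)-one | O=C1C=C[C@H]2C(C)(C)[C@@H](O)CC[C@@]2(C)C1 | intermediate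
13 | (1R,4aR,6S,8aR)-6-hydroxy-1-(hydroxymethyl)-5,5,8a-trimethyl-4a,5,6,7,8,8a-hexahydronaphthalen-2(1H)-one | O=C1C=C[C@H]2C(C)(C)[C@@H](O)CC[C@@]2(C)[C@@H]1CO | intermediate
14 | (1R,4aR,6S,8aR)-6-hydroxy-1-(hydroxymethyl)-5,5,8a-trimethyloctahydronaphthalen-2(1H)-one | O=C1CC[C@H]2C(C)(C)[C@@H](O)CC[C@@]2(C)[C@@H]1CO | intermediate
15 | (2S,4aR,5R,8aR)-5-(hydroxymethyl)-1,1,4a-trimethyl-6-methylidenedecahydronaphthalen-2-ol | C=C1CC[C@H]2C(C)(C)[C@@H](O)CC[C@@]2(C)[C@@H]1CO | intermediate
16 | isofraxidin (7-hydroxy-6,8-dimethoxy-2H-chromen-2-one) | COc1cc2ccc(=O)oc2c(OC)c1O | starting material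
17 | 7-{[(1R,4aR,6S,8aR)-6-hydroxy-5,5,8a-trimethyl-2-methylidenedecahydronaphthalen-1-yl]methoxy}-6,8-dimethoxy-2H-chromen-2-one | C=C1CC[C@H]2C(C)(C)[C@@H](O)CC[C@@]2(C)[C@@H]1COc1c(OC)cc2ccc(=O)oc2c1OC | intermediate
18 | (2S,4aR,5R,8aR)-5-{[(6,8-dimethoxy-2-oxo-2H-chromen-7-yl)oxy]methyl}-1,1,4a-trimethyl-6-methylidenedecahydronaphthalen-2-yl acetate | C=C1CC[C@H]2C(C)(C)[C@@H](OC(C)=O)CC[C@@]2(C)[C@@H]1COc1c(OC)cc2ccc(=O)oc2c1OC | target

Total step count: 13. Longest linear sequence: 13 steps (1 and 2 to 18). Isofraxidin enters as bought.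

Steps most likely to fail

Step 5. Bond formation between the tertiary C4 and the crowded C5 may be outrun by the hydride shift of the activated epoxide to a ketone, by proton loss to an allylic alcohol, or by desilylation of the dienol ether.
- The fallback sets out from 6 and comes back at 12. It uses a doubly activated diene and a different way of moving the carbonyl group.
- Conjugate addition of methanol (NaOMe cat., MeOH) should give the β-methoxy ketone F1.
- IBX dehydrogenation should give the vinylogous ester F2.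
- Shi epoxidation with the same catalyst should give the epoxy vinylogous ester F3.
- Kinetic silylation (LiN(i-Pr)2, t-BuMe2SiCl) should give the 1-methoxy-3-silyloxy diene F4. Its C5 is a much stronger π-nucleophile, so a weak Lewis acid (ZnBr2 or Me2AlCl, CH2Cl2, −78 °C) should be enough to close ring A to the bicyclic vinylogous ester F5.
- i-Bu2AlH should reduce the C6 carbonyl to the methoxy allylic alcohol F6, which on work-up with dilute HCl loses methanol in a Stork–Danheiser transposition and gives 12. Steps 6 to 8 then fall away.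

Step 7. The transposition is an equilibrium that may not lie far enough on the side of the C8 alcohol. Ionisation of the perrhenate ester to an allyl cation may also lead to loss of H5 and diene formation.
- The fallback sets out from 10 and comes back at 11 by an irreversible redox sequence.
- Hydroxyl-directed epoxidation (VO(acac)2, t-BuOOH, CH2Cl2) should give the epoxy diol F7.
- Trivalent titanium (Cp2TiCl from Cp2TiCl2 and Zn, THF) should open the epoxide homolytically at C7 and expel the neighbouring C6 oxygen. This leaves the C6=C7 alkene and the C8 hydroxyl group of 11.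

Step 12. Displacement at the β-branched C11, between the quaternary C10 and the sp2 C8, by a phenol flanked by two methoxy groups may be so slow that the betaine is consumed unproductively or elimination toward C9 sets in.
- The fallback sets out from 15 and comes back at 17 and separates activation from displacement.
- Selective sulfonylation of the primary alcohol (Tf2O, 2,6-lutidine, CH2Cl2, −78 °C) should give the primary triflate F8.
- F8 is then displaced by the caesium salt of 16 (Cs2CO3, MeCN, rt) in a Williamson ether synthesis with a far better leaving group and a free phenoxide.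

Further compounds
F1 | step 5 | (5S)-3-methoxy-5-methyl-5-(4-methylpent-3-en-1-yl)cyclohexan-1-one | CC(C)=CCC[C@@]1(C)CC(OC)CC(=O)C1
F2 | step 5 | (5S)-3-methoxy-5-methyl-5-(4-methylpent-3-en-1-yl)cyclohex-2-en-1-one | CC(C)=CCC[C@@]1(C)CC(OC)=CC(=O)C1
F3 | step 5 | (5S)-5-{2-[(2S)-3,3-dimethyloxiran-2-yl]ethyl}-3-methoxy-5-methylcyclohex-2-en-1-one | CC1(C)O[C@H]1CC[C@@]2(C)CC(OC)=CC(=O)C2
F4 | step 5 | tert-butyl{[(3S)-3-{2-[(2S)-3,3-dimethyloxiran-2-yl]ethyl}-5-methoxy-3-methylcyclohexa-1,5-dien-1-yl]oxy}dimethylsilane | CC1(C)O[C@H]1CC[C@@]2(C)CC(OC)=CC(O[Si](C)(C)C(C)(C)C)=C2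
F5 | step 5 | (4aS,7S,8aR)-7-hydroxy-3-methoxy-4a,8,8-trimethyl-4a,5,6,7,8,8a-hexahydronaphthalen-1(4H)-one | COC1=CC(=O)[C@H]2C(C)(C)[C@@H](O)CC[C@@]2(C)C1
F6 | step 5 | (4aS,7S,8aR)-3-methoxy-4a,8,8-trimethyl-1,4,4a,5,6,7,8,8a-octahydronaphthalene-1,7-diol | COC1=CC(O)[C@H]2C(C)(C)[C@@H](O)CC[C@@]2(C)C1
F7 | step 7 | C7–C8 epoxide of diol 10 | C12OC1C(O)[C@H]3C(C)(C)[C@@H](O)CC[C@@]3(C)C2
F8 | step 12 | [(1R,4aR,6S,8aR)-6-hydroxy-5,5,8a-trimethyl-2-methylidenedecahydronaphthalen-1-yl]methyl trifluoromethanesulfonate | C=C1CC[C@H]2C(C)(C)[C@@H](O)CC[C@@]2(C)[C@@H]1COS(=O)(=O)C(F)(F)F
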